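**Strategy.** Everything rests on opening the oxepine ring at the C–C bond between the CH2 group on flavone C3 and the O‑aryl methine carbon. The key step exploits two features: C2–C3(CH2)–C4 of the pyranone is a latent 2‑methylene‑1,3‑diketone, and the phloroglucinol A ring offers two equivalent ortho oxygens. The precursor is therefore a racemic 3‑aroylchroman‑4‑one with a 2‑oxopropyl ether on the B ring. In one operation a chiral primary amine opens this temporary chromanone ring (retro‑oxa‑Michael, erasing its stereocentre), closes the oxepine by enamine Michael addition with control of the new (R) centre, and the freed phenol rebuilds the pyranone. Methyl addition to the ketone finishes the synthesis.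

Key step: step 9

Assumption: the sense of induction of the cinchona primary amine in step 9 cannot be predicted with certainty; it is taken as adjustable by choosing between the quinidine- and quinine-derived quasi-enantiomers.
Remark on names: flavone numbering (C2, C3, C4, 5–8, 2′–6′) is used for 14, 15 and the F compounds; the stereocentre is the O-aryl CH of the oxepine ring, and it is (R) in the target.

Step 1
Reactants: 1 2,4,6-trihydroxyacetophenone
Product: 2 1-[2,4,6-trihydroxy-3,5-bis(3-methylbut-2-en-1-yl)phenyl]ethanone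
Conditions: prenyl bromide (2.2 equiv), 10% aq. KOH, 0 °C to rt
Reagents that add atoms: prenyl bromide, CC(C)=CCBr
Why: C-Prenylation of the phloroglucinolate (C-alkylation of an ambident phenoxide) should occur at the two equivalent free ring positions, aqueous base favouring C- over O-alkylation; no stereocentre is formed.

Step 2
Reactants: 2 1-[2,4,6-trihydroxy-3,5-bis(3-methylbut-2-en-1-yl)phenyl]ethanone
Product: 3 1-[2-hydroxy-4,6-bis(methoxymethoxy)-3,5-bis(3-methylbut-2-en-1-yl)phenyl]ethanone
Conditions: MOMCl (2.2 equiv), iPr2NEt, CH2Cl2, 0 °C to rt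
Reagents that add atoms: chloromethyl methyl ether, COCCl
Why: Williamson-type acetal formation should protect the two phenols not locked in the hydrogen bond to the acetyl group (the two ortho hydroxyls are equivalent, so one regioisomer results), leaving the chelated OH needed later as the ring oxygen.

Step 3
Reactants: 4 methyl 2,4-dihydroxybenzoate
Product: 5 methyl 2-hydroxy-4-(methoxymethoxy)benzoate
Conditions: MOMCl (1.05 equiv), iPr2NEt, CH2Cl2, 0 °C
Reagents that add atoms: chloromethyl methyl ether, COCCl
Why: Williamson-type etherification should select the 4-OH, which is more acidic and not hydrogen-bonded to the ester carbonyl.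

Step 4
Reactants: 5 methyl 2-hydroxy-4-(methoxymethoxy)benzoate
Product: 6 methyl 4-(methoxymethoxy)-2-(2-oxopropoxy)benzoate
Conditions: chloroacetone, K2CO3, KI (cat.), acetone, 55 °C
Reagents that add atoms: chloroacetone, CC(=O)CCl
Why: Williamson ether synthesis (iodide-assisted SN2) on the remaining phenol; potassium carbonate is too weak to trigger Dieckmann-type closure of the ketone onto the ester.

Step 5
Reactants: 6 methyl 4-(methoxymethoxy)-2-(2-oxopropoxy)benzoate
Product: 7 methyl 4-(methoxymethoxy)-2-[(2-methyl-1,3-dioxolan-2-yl)methoxy]benzoate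
Conditions: TMSOCH2CH2OTMS, TMSOTf (5 mol %), CH2Cl2, −78 to −20 °C; pyridine quench
Reagents that add atoms: 1,2-bis(trimethylsilyloxy)ethane, C[Si](C)(C)OCCO[Si](C)(C)C
Why: Aprotic TMSOTf-catalysed ketalisation masks the enolisable ketone for the strongly basic step that follows, and at low temperature without protic acid the aryl MOM ether should survive.

Step 6
Reactants: 3 1-[2-hydroxy-4,6-bis(methoxymethoxy)-3,5-bis(3-methylbut-2-en-1-yl)phenyl]ethanone; 7 methyl 4-(methoxymethoxy)-2-[(2-methyl-1,3-dioxolan-2-yl)methoxy]benzoate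
Product: 8 1-[2-hydroxy-4,6-bis(methoxymethoxy)-3,5-bis(3-methylbut-2-en-1-yl)phenyl]-3-{4-(methoxymethoxy)-2-[(2-methyl-1,3-dioxolan-2-yl)methoxy]phenyl}propane-1,3-dione
Conditions: LiHMDS (3.3 equiv), THF, −78 °C to rt; aq. NH4Cl
Reagents that add atoms: none
Why: Crossed Claisen condensation: the lithium phenoxide-enolate of 3 is acylated by the non-enolisable ester 7 and the equilibrium is pulled by deprotonation of the β-diketone, while MOM ethers, ketal and prenyl groups are inert to the amide base.

Step 7
Reactants: 8 the β-diketone of step 6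
Product: 10 5,7-bis(methoxymethoxy)-3-{4-(methoxymethoxy)-2-[(2-methyl-1,3-dioxolan-2-yl)methoxy]benzoyl}-6,8-bis(3-methylbut-2-en-1-yl)chroman-4-one (racemic at C3), via methylene diketone 9 (not isolated)
Conditions: 37% aq. HCHO (1.3 equiv), piperidine (10 mol %), AcOH (10 mol %), EtOH, rt
Reagents that add atoms: formaldehyde, C=O
Why: Knoevenagel condensation of formaldehyde at the diketone CH2 gives 9, which the ortho phenol traps by 6-endo-trig oxa-Michael addition to the stable chromanone; its C3 centre forms racemic, which is harmless because step 9 erases it.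

Step 8
Reactants: 10 the protected 3-aroylchromanone
Product: 11 5,7-dihydroxy-3-[4-hydroxy-2-(2-oxopropoxy)benzoyl]-6,8-bis(3-methylbut-2-en-1-yl)chroman-4-one (racemic at C3)
Conditions: 3 M aq. HCl, MeOH/THF, 40 °C
Reagents that add atoms: water, O
Why: Acid-catalysed acetal cleavage (methanolysis of the three MOM ethers, hydrolysis of the dioxolane) frees the phenols and the ketone, while the chromanone ring should persist because its retro-oxa-Michael opening needs base.

Step 9
Reactants: 11 the free 3-aroylchromanone
Product: 14 (R)-acetyl oxepinoflavone [5,7,4′-trihydroxy-6,8-bis(3-methylbut-2-en-1-yl)flavone bridged C3–CH2–CH(COCH3)–O–C2′; R at the CH], via methylene triketone 12 (not isolated), via benzoxepinone triketone 13 (not isolated)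
Conditions: 9-amino-9-deoxy-epi-quinidine or 9-amino-9-deoxy-epi-quinine (20 mol %, whichever leads to the R series), 2-fluorobenzoic acid (40 mol %), THF (0.01 M), 35 °C; then TsOH·H2O (20 mol %), 45 °C
Reagents that add atoms: none
Why: Proposed new method: the amine/carboxylic acid buffer should trigger E1cB retro-oxa-Michael cleavage of the O1–C2 bond of the β-aryloxy 1,3-diketone 11, which erases its racemic C3 centre and unveils the achiral 2-methylene-1,3-diketone 12; the primary amine condenses with the 2-oxopropyl ketone to the enamine on its aryloxy-substituted side, whose carbon adds to the exocyclic CH2 (7-endo-trig) to give 13, and the liberated A-ring phenol then attacks the benzoxepinone carbonyl (6-exo-trig) with acid-promoted loss of water to the 4-pyranone. The closest known reaction types are the amine-catalysed enamine Michael addition of α-alkoxy ketones to alkylidene 1,3-dicarbonyl compounds (including domino Knoevenagel/Michael variants) and the flavanone/chalcone oxa-Michael equilibrium; new here are their merger on a chromanone used as a latent acceptor and the seven-membered closure. The single new stereocentre (R, O-aryl CH) is set in the C–C bond-forming event under catalyst control: the cinchona scaffold shields one enamine face while its protonated quinuclidine hydrogen-bonds the diketone, and one calibration run settles the choice of quasi-enantiomer. The step needs attack from the OCH2 rather than the CH3 side of the ketone (secured by the oxygen-stabilised, more substituted enamine and by 7- versus 9-membered closure), Michael addition rather than 5-exo aldol attack on the ortho aroyl carbonyl (secured by the far higher electrophilicity of the doubly activated methylene and the reversibility of the aldol), and capture of 12 before it is lost (its reclosure to 11 is reversible, the C–C bond formation is not; high dilution suppresses intermolecular addition). Either ortho oxygen of the symmetric trihydroxy-diprenyl A ring gives the same pyranone, so the last ring closure has no regiochemical issue. Only weakly acidic conditions follow the bond formation, so the α-aryloxy ketone centre should not epimerise.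

Step 10
Reactants: 14 the (R)-acetyl oxepinoflavone
Product: 15 target, (R)-5,7,4′-trihydroxy-6,8-bis(3-methylbut-2-en-1-yl)flavone bridged C3–CH2–CH[C(CH3)2OH]–O–C2′ (CNP0328977.2)
Conditions: MeMgBr (6 equiv), THF, −78 to −20 °C; aq. NH4Cl
Reagents that add atoms: methylmagnesium bromide, C[Mg]Br
Why: Grignard 1,2-addition to the methyl ketone, helped by chelation to the α-aryloxy oxygen, after the three phenols have consumed three equivalents; the pyranone carbonyl (a 2,3-disubstituted vinylogous ester chelated by the 5-phenoxide) should stay untouched, no new stereocentre forms, and the low temperature limits enolisation so the (R) centre is retained.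

**Compound list**

1 | 2,4,6-trihydroxyacetophenone | CC(=O)c1c(O)cc(O)cc1O | starting material
2 | 1-[2,4,6-trihydroxy-3,5-bis(3-methylbut-2-en-1-yl)phenyl]ethanone | CC(=O)c1c(O)c(CC=C(C)C)c(O)c(CC=C(C)C)c1O | intermediate
3 | 1-[2-hydroxy-4,6-bis(methoxymethoxy)-3,5-bis(3-methylbut-2-en-1-yl)phenyl]ethanone | CC(=O)c1c(O)c(CC=C(C)C)c(OCOC)c(CC=C(C)C)c1OCOC | intermediate
4 | methyl 2,4-dihydroxybenzoate | COC(=O)c1ccc(O)cc1O | starting material
5 | methyl 2-hydroxy-4-(methoxymethoxy)benzoate | COC(=O)c1ccc(OCOC)cc1O | intermediate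
6 | methyl 4-(methoxymethoxy)-2-(2-oxopropoxy)benzoate | COC(=O)c1ccc(OCOC)cc1OCC(C)=O | intermediate
7 | methyl 4-(methoxymethoxy)-2-[(2-methyl-1,3-dioxolan-2-yl)methoxy]benzoate | COC(=O)c1ccc(OCOC)cc1OCC1(C)OCCO1 | intermediate
8 | 1-[2-hydroxy-4,6-bis(methoxymethoxy)-3,5-diprenylphenyl]-3-{4-(methoxymethoxy)-2-[(2-methyl-1,3-dioxolan-2-yl)methoxy]phenyl}propane-1,3-dione | COCOc1ccc(C(=O)CC(=O)c2c(O)c(CC=C(C)C)c(OCOC)c(CC=C(C)C)c2OCOC)c(OCC2(C)OCCO2)c1 | intermediate
9 | 2-methylidene derivative of diketone 8 (methylene diketone, not isolated) | C=C(C(=O)c1ccc(OCOC)cc1OCC1(C)OCCO1)C(=O)c1c(O)c(CC=C(C)C)c(OCOC)c(CC=C(C)C)c1OCOC | intermediate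
10 | 5,7-bis(methoxymethoxy)-3-{4-(methoxymethoxy)-2-[(2-methyl-1,3-dioxolan-2-yl)methoxy]benzoyl}-6,8-diprenylchroman-4-one (racemic) | COCOc1ccc(C(=O)C2COc3c(CC=C(C)C)c(OCOC)c(CC=C(C)C)c(OCOC)c3C2=O)c(OCC2(C)OCCO2)c1 | intermediate
11 | 5,7-dihydroxy-3-[4-hydroxy-2-(2-oxopropoxy)benzoyl]-6,8-diprenylchroman-4-one (racemic) | CC(=O)COc1cc(O)ccc1C(=O)C1COc2c(CC=C(C)C)c(O)c(CC=C(C)C)c(O)c2C1=O | intermediate
12 | 1-[4-hydroxy-2-(2-oxopropoxy)phenyl]-2-methylidene-3-[2,4,6-trihydroxy-3,5-diprenylphenyl]propane-1,3-dione (not isolated) | C=C(C(=O)c1ccc(O)cc1OCC(C)=O)C(=O)c1c(O)c(CC=C(C)C)c(O)c(CC=C(C)C)c1O | intermediate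
13 | (2R)-2-acetyl-8-hydroxy-4-[2,4,6-trihydroxy-3,5-diprenylbenzoyl]-3,4-dihydro-1-benzoxepin-5(2H)-one (C4 epimers, not isolated) | O=C(c1c(O)c(CC=C(C)C)c(O)c(CC=C(C)C)c1O)C1C[C@H](C(C)=O)Oc2cc(O)ccc2C1=O | intermediate
14 | (R)-acetyl oxepinoflavone: 5,7,4′-trihydroxy-6,8-diprenylflavone bridged C3–CH2–CH(COCH3)–O–C2′ | CC(C)=CCc1c(O)c(CC=C(C)C)c2oc3c(c(=O)c2c1O)C[C@H](C(C)=O)Oc1cc(O)ccc1-3 | intermediate
15 | (R)-5,7,4′-trihydroxy-6,8-diprenylflavone bridged C3–CH2–CH[C(CH3)2OH]–O–C2′ (CNP0328977.2) | CC(C)=CCc1c(O)c(CC=C(C)C)c2oc3c(c(=O)c2c1O)C[C@H](C(C)(C)O)Oc1cc(O)ccc1-3 | target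

**Count.** Total steps: 10. Longest linear sequence: 8 steps (steps 3, 4, 5, 6, 7, 8, 9, 10).

**Steps most likely to fail**

1. Step 9 (proposed new method). Possible failures: loss of the one-carbon unit from 12 by retro-Knoevenagel cleavage; 5-exo aldol closure of the enamine onto the ortho aroyl carbonyl followed by dehydration to a benzofuran; poor facial selectivity in the seven-membered closure. The fallback uses known chemistry and closes the same CH2–CH bond by enolate alkylation. It sets out from 8: cyclodehydration (cat. TsOH, toluene, 4 Å MS, 70 °C) should give the 3-unsubstituted tris-MOM flavone F1. C3-lithiation of the flavone with LDA (THF, −78 °C) and trapping with gaseous formaldehyde should give the 3-(hydroxymethyl)flavone F2. Transketalisation (PPTS, wet acetone, 45 °C) should free the hydroxymethyl methyl ketone F3. Appel bromination (CBr4, PPh3, CH2Cl2, 0 °C) should give the 3-(bromomethyl)flavone ketone F4. Intramolecular C-alkylation of the α-aryloxy ketone enolate under chiral phase-transfer catalysis (N-(9-anthracenylmethyl)cinchoninium or N-(9-anthracenylmethyl)cinchonidinium bromide 10 mol %, CsOH·H2O, toluene/CH2Cl2, −40 °C; using the quasi-enantiomer that delivers the drawn configuration) should give the cyclised tris-MOM ether F5. Methanolysis (3 M HCl, MeOH, 40 °C) would bring the route back at 14.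

2. Step 10. Possible failures: competing attack of the Grignard reagent on the pyranone; enolisation of the α-aryloxy ketone with loss of configuration; precipitation of the magnesium triphenoxide before addition. The fallback sets out from 14: silylation (TBSCl, imidazole, DMF, rt) should give the 7,4′-bis-O-TBS ether F6, the chelated 5-OH staying free. The less basic methylcerium reagent (MeLi, CeCl3, THF, −78 °C) should then add to the now soluble ketone to give the bis-silyl carbinol F7. TBAF buffered with AcOH (THF, 0 °C) would return to 15.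

3. Step 7. Possible failures: over-condensation, either Michael capture of 9 by a second molecule of 8 (methylene-bridged dimer) or a second hydroxymethylation of 10 at C3. The fallback sets out from 8: aminomethylation with one equivalent of dimethylmethylideneammonium iodide (iPr2NEt, CH2Cl2, rt), which avoids free formaldehyde, should give the Mannich base F8. Gentle warming in toluene should expel dimethylamine to 9, which closes to 10 as in the main route.

**Further compounds**

F1 | step 9 | 2-{4-(methoxymethoxy)-2-[(2-methyl-1,3-dioxolan-2-yl)methoxy]phenyl}-5,7-bis(methoxymethoxy)-6,8-diprenyl-4H-chromen-4-one | COCOc1ccc(-c2cc(=O)c3c(OCOC)c(CC=C(C)C)c(OCOC)c(CC=C(C)C)c3o2)c(OCC2(C)OCCO2)c1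
F2 | step 9 | 3-(hydroxymethyl) derivative of F1 | COCOc1ccc(-c2oc3c(CC=C(C)C)c(OCOC)c(CC=C(C)C)c(OCOC)c3c(=O)c2CO)c(OCC2(C)OCCO2)c1
F3 | step 9 | 3-(hydroxymethyl)-5,7-bis(methoxymethoxy)-2-[4-(methoxymethoxy)-2-(2-oxopropoxy)phenyl]-6,8-diprenyl-4H-chromen-4-one | COCOc1ccc(-c2oc3c(CC=C(C)C)c(OCOC)c(CC=C(C)C)c(OCOC)c3c(=O)c2CO)c(OCC(C)=O)c1
F4 | step 9 | 3-(bromomethyl) analogue of F3 | COCOc1ccc(-c2oc3c(CC=C(C)C)c(OCOC)c(CC=C(C)C)c(OCOC)c3c(=O)c2CBr)c(OCC(C)=O)c1
F5 | step 9 | 5,7,4′-tris-O-MOM ether of 14 (R) | CC(C)=CCc1c(OCOC)c(CC=C(C)C)c2oc3c(c(=O)c2c1OCOC)C[C@H](C(C)=O)Oc1cc(OCOC)ccc1-3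
F6 | step 10 | 7,4′-bis-O-TBS ether of 14 (R) | CC(C)=CCc1c(O[Si](C)(C)C(C)(C)C)c(CC=C(C)C)c2oc3c(c(=O)c2c1O)C[C@H](C(C)=O)Oc1cc(O[Si](C)(C)C(C)(C)C)ccc1-3
F7 | step 10 | 7,4′-bis-O-TBS ether of 15 (R) | CC(C)=CCc1c(O[Si](C)(C)C(C)(C)C)c(CC=C(C)C)c2oc3c(c(=O)c2c1O)C[C@H](C(C)(C)O)Oc1cc(O[Si](C)(C)C(C)(C)C)ccc1-3
F8 | step 7 | 2-[(dimethylamino)methyl] derivative of diketone 8 (Mannich base) | CN(C)CC(C(=O)c1ccc(OCOC)cc1OCC1(C)OCCO1)C(=O)c1c(O)c(CC=C(C)C)c(OCOC)c(CC=C(C)C)c1OCOC
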